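## Retrosynthetic overview

1. Target 25 ⇐ silyl ether/methyl ester 23 ⇐ C12–C13 bond by Ni-electrocatalytic decarboxylative alkenylation of the (Z)-alkenyl iodide 17 with the (Z)-acid 21 (21 from a Z-selective α-silyloxy-ketone Wittig).
2. 17 ⇐ aldehyde 16 by Zhao iodo-olefination (11Z) ⇐ allylic alcohol 13 by Eschenmoser–Claisen rearrangement and amide reduction (7E).
3. 13 ⇐ key C2–C3 bond: electrochemical, stereoretentive decarboxylative alkenylation of acid 5 with the (E)-α-bromoacrylate 11 (new); 11 ⇐ 3-bromofuran.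
4. 5 ⇐ (R)-limonene oxide 1 by oxidative ring opening, aldehyde-selective isopropenylation and haloform degradation; the stereocentre is bought.
5. Rings: none is formed. The furan is purchased and the only ring event is the opening of the limonene cyclohexane in step 1.

Assumption: the single stereocentre is (R) (CIP: isopropenyl > CH2CH=C arm > CH2CH2C(CO2H)= arm > H) and maps onto C4 of (R)-(+)-limonene; commercial (+)-limonene oxide (cis/trans mixture), 3-bromofuran, phosphonate 8, phosphonium salt 18 and silyloxyacetone 19 are bought.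

## Route

Step 1
Reactants: 1 (4R)-limonene 1,2-oxide (cis/trans mixture)
Product: 3 (3R)-6-oxo-3-(prop-1-en-2-yl)heptanal, via limonene-1,2-diol 2 (not isolated)
Conditions: H5IO6 (1.2 equiv), THF/H2O, 0 °C to rt
Reagents that add atoms: water O
Why: Acid-mediated hydrolysis of either epoxide epimer gives the 1,2-diol, which periodate cleaves (Malaprade glycol cleavage); C4 of limonene is untouched and becomes C3 (R).

Step 2
Reactants: 3 (3R)-6-oxo-3-(prop-1-en-2-yl)heptanal
Product: 4 (5R)-7-hydroxy-8-methyl-5-(prop-1-en-2-yl)non-8-en-2-one (both C7 epimers)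
Conditions: 2-bromopropene (2.5 equiv), CrCl2 (4 equiv), NiCl2 (2 mol %), DMF, rt
Reagents that add atoms: 2-bromopropene C=C(C)Br
Why: Nozaki–Hiyama–Kishi alkenylation adds the alkenylchromium(III) reagent to the aldehyde only and leaves the methyl ketone alone; the new carbinol centre forms as a mixture, which does not matter because it is destroyed in step 8.

Step 3
Reactants: 4 (5R)-7-hydroxy-8-methyl-5-(prop-1-en-2-yl)non-8-en-2-one
Product: 5 (4R)-6-hydroxy-7-methyl-4-(prop-1-en-2-yl)oct-7-enoic acid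
Conditions: Br2 (3.3 equiv), NaOH, dioxane/H2O, 0 °C; Na2SO3 quench; HCl to pH 3
Reagents that add atoms: sodium hydroxide [Na+].[OH-]
Why: Haloform reaction: the methyl ketone is tribrominated through its enolate and cleaved by hydroxide to the carboxylate, while cold alkaline hypobromite is a poor electrophile for the two 1,1-disubstituted alkenes; the stereocentre carries no acidic hydrogen.

Step 4
Reactants: 6 3-bromofuran
Product: 7 3-(furan-3-yl)propanal
Conditions: allyl alcohol (1.5 equiv), Pd(OAc)2 (3 mol %), n-Bu4NCl, NaHCO3, DMF, 60 °C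
Reagents that add atoms: allyl alcohol C=CCO
Why: Jeffery–Heck arylation of allyl alcohol: the furyl–Pd species adds to the terminal carbon, and β-hydride elimination toward the carbinol followed by tautomerisation gives the 3-arylpropanal.

Step 5
Reactants: 8 methyl 2-[bis(2,2,2-trifluoroethoxy)phosphoryl]acetate
Product: 10 methyl 2-bromo-2-[bis(2,2,2-trifluoroethoxy)phosphoryl]acetate, via dibromophosphonoacetate 9 (not isolated)
Conditions: Br2, NaOH, H2O, 0 °C; crude 9 then SnCl2·2H2O, EtOH/H2O, 0 °C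
Reagents that add atoms: bromine BrBr
Why: Exhaustive α-bromination of the active methylene by hypobromite followed by selective Sn(II) mono-debromination gives the monobromide cleanly and avoids the mono/di mixtures of direct monobromination.

Step 6
Reactants: 7 3-(furan-3-yl)propanal; 10 methyl 2-bromo-2-[bis(2,2,2-trifluoroethoxy)phosphoryl]acetate
Product: 11 methyl (2E)-2-bromo-5-(furan-3-yl)pent-2-enoate
Conditions: t-BuOK, 18-crown-6, THF, −78 °C
Reagents that add atoms: none
Why: Horner–Wadsworth–Emmons olefination with a bis(trifluoroethyl) (Still–Gennari-type) α-bromophosphonate: fast, irreversible elimination from the kinetic adduct places CO2Me cis to the alkyl chain, which is the (E)-α-bromoacrylate (typically ≥ 9:1).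

Step 7
Reactants: 5 (4R)-6-hydroxy-7-methyl-4-(prop-1-en-2-yl)oct-7-enoic acid; 11 methyl (2E)-2-bromo-5-(furan-3-yl)pent-2-enoate
Product: 13 methyl (2Z,5R)-2-[3-(furan-3-yl)propylidene]-7-hydroxy-8-methyl-5-(prop-1-en-2-yl)non-8-enoate, via NHPI ester 12 (not isolated)
Conditions: NHPI, DIC, DMAP (cat.), CH2Cl2, rt; crude 12 then 11 (1.5 equiv), NiCl2·6H2O (10 mol %), 2,2′-bipyridine (10 mol %), AgNO3 (0.3 equiv), DMF, Mg anode/RVC cathode, undivided cell, constant current, rt
Reagents that add atoms: none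
Why: Proposed new method: a Ni-electrocatalytic decarboxylative alkenylation in which the alkenyl partner is a geometrically defined (E)-α-bromo-α,β-unsaturated ester, a class not yet used in this coupling; (bpy)Ni(0/I) should insert into the activated C(sp2)–Br bond with retention, the primary radical released from NHPI ester 12 at the silver-modified cathode (it has no 5-exo acceptor at this stage, and the β-substituent of 11 slows Giese addition) is captured at nickel, and C(sp3)–C(sp2) reductive elimination from Ni(III) is expected to outrun C-to-O (allenoate) isomerisation of the α-ester alkenylnickel, so the cis CO2Me/CH2CH2-furyl relationship of 11 is carried into the (Z)-2-alkyl-2-enoate; the closest known reactions are the Ni-electrocatalytic decarboxylative alkenylation of NHPI esters with alkyl-substituted alkenyl halides (as in step 12) and the stereoretentive Pd-catalysed Negishi coupling of (E)-α-bromoacrylates with alkylzinc reagents; the stereocentre is remote and untouched.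

Step 8
Reactants: 13 methyl (2Z,5R)-2-[3-(furan-3-yl)propylidene]-7-hydroxy-8-methyl-5-(prop-1-en-2-yl)non-8-enoate
Product: 15 methyl (2Z,5R,7E)-11-(dimethylamino)-2-[3-(furan-3-yl)propylidene]-8-methyl-11-oxo-5-(prop-1-en-2-yl)undec-7-enoate, via ketene N,O-acetal 14 (not isolated)
Conditions: MeC(OMe)2NMe2 (4 equiv), xylene, 140 °C, MeOH distilled off
Reagents that add atoms: N,N-dimethylacetamide dimethyl acetal CC(OC)(OC)N(C)C
Why: Eschenmoser–Claisen rearrangement: the chair transition state keeps the C6 substituent equatorial, away from the NMe2 group, so the new C7=C8 bond is E (≥ 95:5) from either carbinol epimer, and the carbinol centre disappears.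

Step 9
Reactants: 15 methyl (2Z,5R,7E)-11-(dimethylamino)-2-[3-(furan-3-yl)propylidene]-8-methyl-11-oxo-5-(prop-1-en-2-yl)undec-7-enoate
Product: 16 methyl (2Z,5R,7E)-2-[3-(furan-3-yl)propylidene]-8-methyl-11-oxo-5-(prop-1-en-2-yl)undec-7-enoate
Conditions: Cp2Zr(H)Cl (1.6 equiv), THF, rt, 20 min; H2O/SiO2 work-up
Reagents that add atoms: none
Why: Schwartz-reagent reduction of a tertiary amide to the aldehyde (hydrozirconation of the amide C=O, hydrolysis on work-up); the ester, the furan and the hindered alkenes do not react in this time.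

Step 10
Reactants: 16 methyl (2Z,5R,7E)-2-[3-(furan-3-yl)propylidene]-8-methyl-11-oxo-5-(prop-1-en-2-yl)undec-7-enoate
Product: 17 methyl (2Z,5R,7E,11Z)-2-[3-(furan-3-yl)propylidene]-12-iodo-8-methyl-5-(prop-1-en-2-yl)trideca-7,11-dienoate
Conditions: EtPPh3I, n-BuLi, THF, 0 °C to rt; I2, −78 °C; NaHMDS, −78 to −20 °C; then 16, −78 °C
Reagents that add atoms: ethyltriphenylphosphonium iodide CC[P+](c1ccccc1)(c1ccccc1)c1ccccc1.[I-]; iodine II
Why: Zhao (Stork–Zhao-type) iodo-olefination: the α-iodo ylide gives the (Z)-2-iodoalk-2-ene, iodine cis to the chain (usually ≥ 10:1), under kinetic Wittig control; the enoate is inert at −78 °C.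

Step 11
Reactants: 18 (3-carboxypropyl)triphenylphosphonium bromide; 19 1-[(tert-butyldimethylsilyl)oxy]propan-2-one
Product: 21 (4Z)-6-[(tert-butyldimethylsilyl)oxy]-5-methylhex-4-enoic acid, via phosphorus ylide 20 (not isolated)
Conditions: NaHMDS (2.05 equiv), THF, 0 °C; 19, −78 °C to rt; 1 M HCl work-up
Reagents that add atoms: none
Why: Wittig reaction of a non-stabilised ylide with an α-silyloxy ketone (Still's Z-selective trisubstituted olefination): the oxygenated CH2 ends up cis to the ylide-derived chain, giving the (Z)-allylic silyl ether.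

Step 12
Reactants: 17 methyl (2Z,5R,7E,11Z)-2-[3-(furan-3-yl)propylidene]-12-iodo-8-methyl-5-(prop-1-en-2-yl)trideca-7,11-dienoate; 21 (4Z)-6-[(tert-butyldimethylsilyl)oxy]-5-methylhex-4-enoic acid
Product: 23 methyl (2Z,5R,7E,11Z,15Z)-17-[(tert-butyldimethylsilyl)oxy]-2-[3-(furan-3-yl)propylidene]-8,12,16-trimethyl-5-(prop-1-en-2-yl)heptadeca-7,11,15-trienoate, via NHPI ester 22 (not isolated)
Conditions: 21 (1.5 equiv), NHPI, DIC, DMAP (cat.), CH2Cl2, rt; crude 22 then 17, NiCl2·6H2O (10 mol %), 2,2′-bipyridine (10 mol %), AgNO3 (0.3 equiv), DMF, Mg anode/RVC cathode, constant current, rt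
Reagents that add atoms: none
Why: Ni-electrocatalytic decarboxylative alkenylation of a redox-active ester with an alkenyl iodide (known reaction type): the homoallylic primary radical is captured by the alkenyl–Ni(II) species and reductive elimination keeps the Z geometry of both olefins.

Step 13
Reactants: 23 methyl (2Z,5R,7E,11Z,15Z)-17-[(tert-butyldimethylsilyl)oxy]-2-[3-(furan-3-yl)propylidene]-8,12,16-trimethyl-5-(prop-1-en-2-yl)heptadeca-7,11,15-trienoate
Product: 25 (2Z,5R,7E,11Z,15Z)-2-[3-(furan-3-yl)propylidene]-17-hydroxy-8,12,16-trimethyl-5-(prop-1-en-2-yl)heptadeca-7,11,15-trienoic acid, via hydroxy ester 24 (not isolated)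
Conditions: TBAF (1.5 equiv), THF, rt; then LiOH·H2O (10 equiv), MeOH/H2O, 50 °C; 1 M HCl to pH 3–4 at 0 °C
Reagents that add atoms: lithium hydroxide [Li+].[OH-]
Why: Fluoride desilylation followed by saponification in the same flask; hydroxide hydrolyses the hindered (Z)-2-alkyl-2-enoate without isomerisation, and no stereocentre is touched.

## Compound list

1 | (4R)-1-methyl-4-(prop-1-en-2-yl)-7-oxabicyclo[4.1.0]heptane, (R)-(+)-limonene 1,2-oxide, cis/trans mixture | CC12OC1C[C@@H](CC2)C(=C)C | starting material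
2 | (4R)-1-methyl-4-(prop-1-en-2-yl)cyclohexane-1,2-diol (limonene-1,2-diol, diastereomer mixture) | CC1(O)C(O)C[C@@H](CC1)C(=C)C | intermediate (not isolated)
3 | (3R)-6-oxo-3-(prop-1-en-2-yl)heptanal | C=C(C)[C@@H](CC=O)CCC(C)=O | intermediate
4 | (5R)-7-hydroxy-8-methyl-5-(prop-1-en-2-yl)non-8-en-2-one (both C7 epimers) | C=C(C)[C@@H](CC(O)C(C)=C)CCC(C)=O | intermediate
5 | (4R)-6-hydroxy-7-methyl-4-(prop-1-en-2-yl)oct-7-enoic acid (both C6 epimers) | C=C(C)[C@@H](CC(O)C(C)=C)CCC(=O)O | intermediate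
6 | 3-bromofuran | Brc1ccoc1 | starting material
7 | 3-(furan-3-yl)propanal | O=CCCc1ccoc1 | intermediate
8 | methyl 2-[bis(2,2,2-trifluoroethoxy)phosphoryl]acetate | COC(=O)CP(=O)(OCC(F)(F)F)OCC(F)(F)F | starting material
9 | methyl 2,2-dibromo-2-[bis(2,2,2-trifluoroethoxy)phosphoryl]acetate | COC(=O)C(Br)(Br)P(=O)(OCC(F)(F)F)OCC(F)(F)F | intermediate (not isolated)
10 | methyl 2-bromo-2-[bis(2,2,2-trifluoroethoxy)phosphoryl]acetate (racemic) | COC(=O)C(Br)P(=O)(OCC(F)(F)F)OCC(F)(F)F | intermediate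
11 | methyl (2E)-2-bromo-5-(furan-3-yl)pent-2-enoate (CO2Me cis to the CH2CH2-furyl chain) | COC(=O)/C(Br)=C\CCc1ccoc1 | intermediate
12 | 1,3-dioxoisoindolin-2-yl (4R)-6-hydroxy-7-methyl-4-(prop-1-en-2-yl)oct-7-enoate | C=C(C)[C@@H](CC(O)C(C)=C)CCC(=O)ON1C(=O)c2ccccc2C1=O | intermediate (not isolated)
13 | methyl (2Z,5R)-2-[3-(furan-3-yl)propylidene]-7-hydroxy-8-methyl-5-(prop-1-en-2-yl)non-8-enoate (both C7 epimers) | C=C(C)[C@@H](CC(O)C(C)=C)CC/C(=C/CCc1ccoc1)C(=O)OC | intermediate
14 | methyl (2Z,5R)-7-{[1-(dimethylamino)ethenyl]oxy}-2-[3-(furan-3-yl)propylidene]-8-methyl-5-(prop-1-en-2-yl)non-8-enoate (ketene N,O-acetal) | C=C(C)[C@@H](CC(OC(=C)N(C)C)C(C)=C)CC/C(=C/CCc1ccoc1)C(=O)OC | intermediate (not isolated)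
15 | methyl (2Z,5R,7E)-11-(dimethylamino)-2-[3-(furan-3-yl)propylidene]-8-methyl-11-oxo-5-(prop-1-en-2-yl)undec-7-enoate | C=C(C)[C@@H](C/C=C(\C)CCC(=O)N(C)C)CC/C(=C/CCc1ccoc1)C(=O)OC | intermediate
16 | methyl (2Z,5R,7E)-2-[3-(furan-3-yl)propylidene]-8-methyl-11-oxo-5-(prop-1-en-2-yl)undec-7-enoate | C=C(C)[C@@H](C/C=C(\C)CCC=O)CC/C(=C/CCc1ccoc1)C(=O)OC | intermediate
17 | methyl (2Z,5R,7E,11Z)-2-[3-(furan-3-yl)propylidene]-12-iodo-8-methyl-5-(prop-1-en-2-yl)trideca-7,11-dienoate | C=C(C)[C@@H](C/C=C(\C)CC/C=C(/C)I)CC/C(=C/CCc1ccoc1)C(=O)OC | intermediate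
18 | (3-carboxypropyl)triphenylphosphonium bromide | OC(=O)CCC[P+](c1ccccc1)(c1ccccc1)c1ccccc1.[Br-] | starting material
19 | 1-[(tert-butyldimethylsilyl)oxy]propan-2-one | CC(=O)CO[Si](C)(C)C(C)(C)C | starting material
20 | sodium 4-(triphenyl-λ5-phosphanylidene)butanoate | [Na+].[O-]C(=O)CCC=P(c1ccccc1)(c1ccccc1)c1ccccc1 | intermediate (not isolated)
21 | (4Z)-6-[(tert-butyldimethylsilyl)oxy]-5-methylhex-4-enoic acid | OC(=O)CC/C=C(/C)CO[Si](C)(C)C(C)(C)C | intermediate
22 | 1,3-dioxoisoindolin-2-yl (4Z)-6-[(tert-butyldimethylsilyl)oxy]-5-methylhex-4-enoate | O=C(CC/C=C(/C)CO[Si](C)(C)C(C)(C)C)ON1C(=O)c2ccccc2C1=O | intermediate (not isolated)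
23 | methyl (2Z,5R,7E,11Z,15Z)-17-[(tert-butyldimethylsilyl)oxy]-2-[3-(furan-3-yl)propylidene]-8,12,16-trimethyl-5-(prop-1-en-2-yl)heptadeca-7,11,15-trienoate | C=C(C)[C@@H](C/C=C(\C)CC/C=C(/C)CC/C=C(/C)CO[Si](C)(C)C(C)(C)C)CC/C(=C/CCc1ccoc1)C(=O)OC | intermediate
24 | methyl (2Z,5R,7E,11Z,15Z)-2-[3-(furan-3-yl)propylidene]-17-hydroxy-8,12,16-trimethyl-5-(prop-1-en-2-yl)heptadeca-7,11,15-trienoate | C=C(C)[C@@H](C/C=C(\C)CC/C=C(/C)CC/C=C(/C)CO)CC/C(=C/CCc1ccoc1)C(=O)OC | intermediate (not isolated)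
25 | (2Z,5R,7E,11Z,15Z)-2-[3-(furan-3-yl)propylidene]-17-hydroxy-8,12,16-trimethyl-5-(prop-1-en-2-yl)heptadeca-7,11,15-trienoic acid (CNP0258614.1) | C=C(C)[C@@H](C/C=C(\C)CC/C=C(/C)CC/C=C(/C)CO)CC/C(=C/CCc1ccoc1)C(=O)O | target

## Step count and risks

Total step count: 13. Longest linear sequence: 9 (steps 1, 2, 3, 7, 8, 9, 10, 12, 13).

The three steps most likely to fail:

Step 7, the proposed new coupling. It can fail through cathodic hydrodebromination or homocoupling of 11, through E/Z leakage at an α-ester alkenylnickel, or through slow capture of the radical (competing 1,5-hydrogen shift). The fallback uses known chemistry only, sets out from 5 and comes back at 13. Acid 5 is converted with N-hydroxypyridine-2-thione and DCC into the Barton ester 2-thioxopyridin-1(2H)-yl (4R)-6-hydroxy-7-methyl-4-(prop-1-en-2-yl)oct-7-enoate F1, which is photolysed (tungsten lamp) with CHI3 to the primary iodide (5S)-7-iodo-2-methyl-5-(prop-1-en-2-yl)hept-1-en-3-ol F2 (Barton decarboxylative iodination; the descriptor changes only because iodine raises the priority of that arm). F2 alkylates the anion of phosphonate 8 (NaH, DMSO) to give methyl (5R)-2-[bis(2,2,2-trifluoroethoxy)phosphoryl]-7-hydroxy-8-methyl-5-(prop-1-en-2-yl)non-8-enoate F3. Still–Gennari olefination of F3 with aldehyde 7 (KHMDS 2 equiv, 18-crown-6, THF, −78 °C) gives the (Z)-enoate 13 directly. Steps 5 and 6 are then not needed.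

Step 3, the haloform reaction. Hypobromite may brominate an alkene or oxidise the allylic alcohol. The fallback sets out from 4 and comes back at 5. Kinetic enolisation at the methyl group (KHMDS 2.2 equiv, THF, −78 °C) and hydroxylation with the Davis oxaziridine give (5R)-1,7-dihydroxy-8-methyl-5-(prop-1-en-2-yl)non-8-en-2-one F4. NaIO4 in aqueous THF cleaves this α-hydroxy ketone to acid 5 without any electrophilic halogen.

Step 10, the Zhao olefination. It often gives a modest yield, some E isomer and some de-iodinated alkene. The fallback sets out from 16 and comes back at 23. Ramirez dibromo-olefination (CBr4, PPh3, Et3N, CH2Cl2, 0 °C) gives methyl (2Z,5R,7E)-12,12-dibromo-2-[3-(furan-3-yl)propylidene]-8-methyl-5-(prop-1-en-2-yl)dodeca-7,11-dienoate F5. Pd-catalysed trans-selective monomethylation (Me2Zn, PdCl2(DPEphos), THF, rt) replaces only the bromine trans to the chain and gives the (Z)-alkenyl bromide methyl (2Z,5R,7E,11Z)-12-bromo-2-[3-(furan-3-yl)propylidene]-8-methyl-5-(prop-1-en-2-yl)trideca-7,11-dienoate F6. F6 is used in place of 17 under the step 12 conditions to reach 23.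

Further compounds

F1 | step 7 | 2-thioxopyridin-1(2H)-yl (4R)-6-hydroxy-7-methyl-4-(prop-1-en-2-yl)oct-7-enoate | C=C(C)[C@@H](CC(O)C(C)=C)CCC(=O)On1ccccc1=S
F2 | step 7 | (5S)-7-iodo-2-methyl-5-(prop-1-en-2-yl)hept-1-en-3-ol | C=C(C)[C@@H](CC(O)C(C)=C)CCI
F3 | step 7 | methyl (5R)-2-[bis(2,2,2-trifluoroethoxy)phosphoryl]-7-hydroxy-8-methyl-5-(prop-1-en-2-yl)non-8-enoate | C=C(C)[C@@H](CC(O)C(C)=C)CCC(C(=O)OC)P(=O)(OCC(F)(F)F)OCC(F)(F)F
F4 | step 3 | (5R)-1,7-dihydroxy-8-methyl-5-(prop-1-en-2-yl)non-8-en-2-one | C=C(C)[C@@H](CC(O)C(C)=C)CCC(=O)CO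
F5 | step 10 | methyl (2Z,5R,7E)-12,12-dibromo-2-[3-(furan-3-yl)propylidene]-8-methyl-5-(prop-1-en-2-yl)dodeca-7,11-dienoate | C=C(C)[C@@H](C/C=C(\C)CCC=C(Br)Br)CC/C(=C/CCc1ccoc1)C(=O)OC
F6 | step 10 | methyl (2Z,5R,7E,11Z)-12-bromo-2-[3-(furan-3-yl)propylidene]-8-methyl-5-(prop-1-en-2-yl)trideca-7,11-dienoate | C=C(C)[C@@H](C/C=C(\C)CC/C=C(/C)Br)CC/C(=C/CCc1ccoc1)C(=O)OC
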